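**Retrosynthetic overview**

1. Target 24 ⇒ E-iodoalkene 21 + 4-stannylbutenolide 23 (Stille, C12–C13); the butenolide ring is bought ready-made.
2. The 6α,7β-diacetoxy-8β-hydroxy array of ring B ⇒ the C6=C7 silyl enol ether of adduct 9. Oxygen goes to C6 (Rubottom), the enol ether is moved to C7=C8 through the 6,7-dione, oxygen goes to C8 (second Rubottom), then hydride to C6 from the β-face and to C7 by delivery from the 6α-hydroxyl.
3. Adduct 9 ⇒ open-chain tetraenal 8 by cutting C5–C10 and C8–C9. The strategy rests on ring B (C5–C10): with C7 as a silyl enol ether and a formyl group (C11) on C9 it is a cyclohexene retron (diene C5=C6–C7=C8, dienophile C9=C10), and C1–C4, holding the Z C3=C4 alkene, is the four-atom tether that becomes ring A. Rings A and B form together in one intramolecular Diels–Alder step.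
4. 8 ⇒ iodo enal 4 + boryl enone 6 (Suzuki, C4–C5); 4 ⇒ pent-4-enal 1 (Z-iodo-olefination, then cross-metathesis with methacrolein 3); 6 ⇒ hex-4-yn-3-one 5.

Key step: step 6

Remark on locants: clerodane numbering is used; α is the face of the C5 and C9 methyl groups (C19, C20), β the face of H-10.
Assumption: the facial sense of the boron catalyst is taken from the usual model for 2-substituted acroleins, which calls for the catalyst from (R)-diphenylprolinol; were the sense the reverse, the (S)-derived catalyst would be used and nothing else would change.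

**Step 1**
Reactants: 1 pent-4-enal
Product: 2 (5Z)-6-iodohepta-1,5-diene
Conditions: EtPPh3I, n-BuLi, THF, 0 °C; I2, −78 °C; NaN(SiMe3)2, −78 to −20 °C; then 1, −78 °C to rt
Reagents that add atoms: ethyltriphenylphosphonium iodide CC[P+](c1ccccc1)(c1ccccc1)c1ccccc1.[I-]; iodine II
Why: Stork–Zhao-type Wittig olefination with the α-iodo ylide (made in the flask by deprotonation, iodination and a second deprotonation) is Z-selective for unbranched aldehydes, so iodine should end cis to the chain, and the terminal alkene is inert.

**Step 2**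
Reactants: 2 (5Z)-6-iodohepta-1,5-diene; 3 methacrolein
Product: 4 (2E,6Z)-7-iodo-2-methylocta-2,6-dienal
Conditions: 3 (10 equiv), second-generation Hoveyda–Grubbs catalyst RuCl2(H2IMes)(=CH-C6H4-2-Oi-Pr) (5 mol%), CH2Cl2, 40 °C
Reagents that add atoms: none
Why: Olefin cross-metathesis of a terminal alkene with excess methacrolein should give the 2-methyl-2-enal with high E selectivity, and the trisubstituted iodoalkene is too hindered to engage the ruthenium carbene.

**Step 3**
Reactants: 5 hex-4-yn-3-one
Product: 6 (4Z)-5-(pinacolboryl)hex-4-en-3-one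
Conditions: B2pin2 (1.05 equiv), CuCl (5 mol%), NaOt-Bu (10 mol%), 4,5-bis(diphenylphosphino)-9,9-dimethylxanthene (5 mol%), MeOH (2 equiv), THF, 0 °C
Reagents that add atoms: bis(pinacolato)diboron CC1(C)OB(OC1(C)C)B1OC(C)(C)C(C)(C)O1
Why: Copper-catalysed conjugate borylation (borylcupration of the ynone, then protonation by methanol) is a syn addition of boron and hydrogen, which places boron trans to the carbonyl group.

**Step 4**
Reactants: 4 (2E,6Z)-7-iodo-2-methylocta-2,6-dienal; 6 (4Z)-5-(pinacolboryl)hex-4-en-3-one
Product: 7 (2E,6Z,8E)-2,7,8-trimethyl-10-oxododeca-2,6,8-trienal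
Conditions: Pd(OAc)2 (5 mol%), 2-dicyclohexylphosphino-2′,6′-dimethoxybiphenyl (10 mol%), K3PO4 (3 equiv), THF–H2O 10:1, 40 °C
Reagents that add atoms: none
Why: Suzuki–Miyaura coupling goes with retention at both sp2 carbons, so the Z geometry of the iodide (C3=C4) and the boronate geometry (C4 trans to C7 across C5=C6) pass into the diene, and the phosphate base should leave the enal and the ethyl ketone alone.

**Step 5**
Reactants: 7 (2E,6Z,8E)-2,7,8-trimethyl-10-oxododeca-2,6,8-trienal
Product: 8 (2E,6Z,8E,10Z)-2,7,8-trimethyl-10-(triisopropylsilyloxy)dodeca-2,6,8,10-tetraenal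
Conditions: i-Pr3SiOTf (1.1 equiv), Et3N (2 equiv), CH2Cl2, −78 °C
Reagents that add atoms: triisopropylsilyl trifluoromethanesulfonate CC(C)[Si](C(C)C)(C(C)C)OS(=O)(=O)C(F)(F)F
Why: Soft enolisation of the ethyl ketone (silyl triflate and amine, α′-deprotonation of an enone) should give the cross-conjugated 2-silyloxydiene as the Z enol ether (oxygen cis to methyl); the enal has no α-hydrogen and could react only by slower γ-deprotonation, and triisopropylsilyl is chosen for its resistance to the acidic catalyst of step 6.

**Step 6**
Reactants: 8 (2E,6Z,8E,10Z)-2,7,8-trimethyl-10-(triisopropylsilyloxy)dodeca-2,6,8,10-tetraenal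
Product: 9 trans-octalin 9-carbaldehyde 7-triisopropylsilyl enol ether
Conditions: oxazaborolidinium triflimide from (R)-α,α-diphenylprolinol, (o-TolBO)3 and (CF3SO2)2NH (20 mol%), CH2Cl2 (0.02 M), −78 to −40 °C
Reagents that add atoms: none
Why: The N-protonated oxazaborolidine binds the formyl oxygen of the s-trans 2-methylenal and lowers its LUMO, and a concerted, asynchronous [4+2] cycloaddition with the tethered 2-silyloxydiene follows, the C5–C10 bond to the enal β-carbon running ahead of C8–C9. The closest known reaction type is the oxazaborolidinium-catalysed intramolecular Diels–Alder reaction of trienals with 2-substituted enal dienophiles, together with intermolecular additions of 2-silyloxydienes under the same catalysts. Ring B is the new cyclohexene made from diene C5–C8 and dienophile C9=C10, and ring A closes in the same event through the C5–C10 bond, with the four-atom tether C1–C4 held exo (fused 1,7,9-decatriene mode) and pre-folded by the Z C3=C4 alkene. C9 and C10 follow from the E enal (C20 and C1 cis), C5 and C8 from the diene geometry (C4 and C17 outside, C19 inside), and their mutual relation from the formyl-endo, tether-exo transition state (trans fusion; C19 and C20 on the α-face; H-10, the formyl group and C17 on the β-face). The absolute sense comes from the catalyst, whose phenyl group covers one face of the bound enal so that C8 adds to the Si face of C9. The step needs endo and enantiofacial selectivity, secured by the catalyst on the formyl group and the fixed alkene geometries, and it needs the tether to override the para preference of the 2-silyloxydiene, which the fused six-membered closure provides because the alternative is a strained bridged ring; high dilution is meant to hold back intermolecular Mukaiyama-type addition.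

**Step 7**
Reactants: 9 trans-octalin 9-carbaldehyde 7-triisopropylsilyl enol ether
Product: 10 9β-[(E)-2-iodoethenyl] trans-octalin 7-triisopropylsilyl enol ether
Conditions: CrCl2 (8 equiv), CHI3 (3 equiv), THF–dioxane, 0 °C to rt
Reagents that add atoms: iodoform IC(I)I
Why: Takai olefination (geminal dichromium reagent from iodoform and divalent chromium) should convert even this α-quaternary, non-enolisable aldehyde into the E-iodoalkene under neutral conditions that the silyl enol ether tolerates, and it turns the aldehyde into a handle that survives every later step.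

**Step 8**
Reactants: 10 9β-[(E)-2-iodoethenyl] trans-octalin 7-triisopropylsilyl enol ether
Product: 13 6β-hydroxy 7-ketone (8β-methyl; C6 or C8 epimers tolerated), via silyloxy epoxide 11 (not isolated), via 6β-silyloxy ketone 12 (not isolated)
Conditions: m-CPBA (1.05 equiv), NaHCO3, CH2Cl2, −40 to 0 °C; then Bu4NF, AcOH, THF, 0 °C to rt
Reagents that add atoms: 3-chloroperoxybenzoic acid OOC(=O)c1cccc(Cl)c1
Why: Rubottom oxidation: the silyl enol ether should be epoxidised much faster than the ring A alkene or the iodoalkene and on the β-face (the pseudoaxial C19 methyl next to C6 covers the α-face), the epoxide rearranges with 1,4-silyl shift and buffered fluoride frees the alcohol; the configurations at C6 and C8 do not matter because both carbons become trigonal in steps 9 and 10.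

**Step 9**
Reactants: 13 6β-hydroxy 7-ketone
Product: 14 diosphenol (7-hydroxy-Δ7-en-6-one)
Conditions: Dess–Martin periodinane, NaHCO3, CH2Cl2, 0 °C to rt
Reagents that add atoms: none
Why: Oxidation of an α-hydroxy ketone to the 1,2-dione with a hypervalent iodine reagent; because C5 is quaternary the dione can enolise only toward C8, so every C6 or C8 epimer of 13 should converge on one diosphenol.

**Step 10**
Reactants: 14 diosphenol (7-hydroxy-Δ7-en-6-one)
Product: 15 7-(tert-butyldimethylsilyloxy)-Δ7-en-6-one
Conditions: t-BuMe2SiOTf, Et3N, CH2Cl2, −78 to 0 °C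
Reagents that add atoms: tert-butyldimethylsilyl trifluoromethanesulfonate CC(C)(C)[Si](C)(C)OS(=O)(=O)C(F)(F)F
Why: O-silylation of the enol (or soft enolisation of the diketo tautomer, which has only H-8 to lose) can give one silyl enol ether only; it masks C7 and leaves C6 as the single free carbonyl group.

**Step 11**
Reactants: 15 7-(tert-butyldimethylsilyloxy)-Δ7-en-6-one
Product: 16 6α-hydroxy-7-(tert-butyldimethylsilyloxy)-Δ7-ene
Conditions: i-Bu2AlH, CH2Cl2, −78 °C; aqueous KNaC4H4O6 work-up; used without delay
Reagents that add atoms: none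
Why: 1,2-Reduction of the enone carbonyl with an aluminium hydride; hydride should add to C6 from the β-face because the pseudoaxial C19 methyl on the neighbouring quaternary C5 covers the α-face, which sets 6α-OH, and the silyl enol ether and iodoalkene do not react at −78 °C.

**Step 12**
Reactants: 16 6α-hydroxy-7-(tert-butyldimethylsilyloxy)-Δ7-ene
Product: 18 6α-hydroxy-8β-(tert-butyldimethylsilyloxy) 7-ketone, via silyloxy epoxide 17 (not isolated)
Conditions: m-CPBA (1.05 equiv), NaHCO3, CH2Cl2, −40 to 0 °C
Reagents that add atoms: 3-chloroperoxybenzoic acid OOC(=O)c1cccc(Cl)c1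
Why: Second Rubottom oxidation: the tetrasubstituted silyl enol ether is by far the most nucleophilic alkene, the peracid should add to the β-face of C7=C8 because the axial C20 methyl on C9 and the C19 methyl on C5 cover the α-face, and the silyl group moves to the new oxygen, giving the 8β-silyloxy-8α-methyl 7-ketone.

**Step 13**
Reactants: 18 6α-hydroxy-8β-(tert-butyldimethylsilyloxy) 7-ketone
Product: 19 6α,7β-diol 8β-silyl ether
Conditions: Me4NBH(OAc)3, MeCN–AcOH, −30 to 0 °C
Reagents that add atoms: none
Why: Hydroxyl-directed reduction of the Evans–Saksena type: triacetoxyborohydride reduces a ketone only after exchange with a nearby hydroxyl, the only free one is the equatorial 6α-OH (the tertiary oxygen is silylated), and the resulting alkoxyborohydride should deliver hydride to C7 along the axial direction on the α-face with boron held outside the ring, so that only hydrogen passes between the C19 and C20 methyls and the equatorial 7β-OH, trans to 6α-OH, results.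

**Step 14**
Reactants: 19 6α,7β-diol 8β-silyl ether
Product: 20 6α,7β-diacetate 8β-silyl ether
Conditions: Ac2O, DMAP, pyridine, rt
Reagents that add atoms: acetic anhydride CC(=O)OC(C)=O
Why: DMAP-catalysed acylation of the two secondary equatorial alcohols; the tertiary oxygen is still silylated.

**Step 15**
Reactants: 20 6α,7β-diacetate 8β-silyl ether
Product: 21 6α,7β-diacetoxy-8β-hydroxy E-iodoalkene
Conditions: HF·pyridine, pyridine, THF, 0 to 40 °C
Reagents that add atoms: none
Why: Fluoride cleavage of the tertiary silyl ether under acidic, non-basic conditions, which should avoid acetyl migration from O7 to the cis tertiary oxygen and leave the acetates, the iodoalkene and the ring A alkene untouched.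

**Step 16**
Reactants: 22 4-bromofuran-2(5H)-one
Product: 23 4-(tributylstannyl)furan-2(5H)-one
Conditions: (Bu3Sn)2, Pd(PPh3)4 (5 mol%), toluene, 100 °C
Reagents that add atoms: hexabutylditin CCCC[Sn](CCCC)(CCCC)[Sn](CCCC)(CCCC)CCCC
Why: Palladium-catalysed stannylation of a vinylogous acyl bromide with a distannane (oxidative addition, tin–tin transmetalation, reductive elimination).

**Step 17**
Reactants: 21 6α,7β-diacetoxy-8β-hydroxy E-iodoalkene; 23 4-(tributylstannyl)furan-2(5H)-one
Product: 24 target CNP0383656.1
Conditions: Pd2(dba)3 (5 mol%), AsPh3 (20 mol%), CuI (10 mol%), DMF, rt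
Reagents that add atoms: none
Why: Stille coupling of the E-iodoalkene with the 4-stannylbutenolide goes with retention of alkene geometry under neutral conditions that the acetates, the free tertiary alcohol and the base-sensitive butenolide should tolerate.

**Compound list**

Compounds 10–21 keep the ring A Δ3 alkene, the 4-, 5α- and 9α-methyl groups, 10β-H, the trans ring fusion and the 9β-(E)-2-iodoethenyl group.

1 | pent-4-enal | C=CCCC=O | starting material
2 | (5Z)-6-iodohepta-1,5-diene | C=CCC/C=C(/C)I | intermediate
3 | methacrolein (2-methylprop-2-enal) | CC(=C)C=O | starting material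
4 | (2E,6Z)-7-iodo-2-methylocta-2,6-dienal | O=C/C(C)=C/CC/C=C(/C)I | intermediate
5 | hex-4-yn-3-one | CCC(=O)C#CC | starting material
6 | (4Z)-5-(4,4,5,5-tetramethyl-1,3,2-dioxaborolan-2-yl)hex-4-en-3-one | CCC(=O)/C=C(\C)B1OC(C)(C)C(C)(C)O1 | intermediate
7 | (2E,6Z,8E)-2,7,8-trimethyl-10-oxododeca-2,6,8-trienal | O=C/C(C)=C/CC/C=C(C)\C(C)=C\C(=O)CC | intermediate
8 | (2E,6Z,8E,10Z)-2,7,8-trimethyl-10-(triisopropylsilyloxy)dodeca-2,6,8,10-tetraenal (key-step precursor) | O=C/C(C)=C/CC/C=C(C)\C(C)=C\C(O[Si](C(C)C)(C(C)C)C(C)C)=C\C | intermediate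
9 | 1,2,4a,5-tetramethyl-3-(triisopropylsilyloxy)-1,2,4a,7,8,8a-hexahydronaphthalene-1-carbaldehyde, trans-fused; clerodane locants: Δ3, Δ6, 7-OSi, 5α-Me, 8β-Me, 9α-Me, 9β-CHO, 10β-H (key-step product) | C1=C(O[Si](C(C)C)(C(C)C)C(C)C)[C@H](C)[C@](C)(C=O)[C@H]2CCC=C(C)[C@]12C | intermediate
10 | as 9 with 9β-[(E)-2-iodoethenyl] in place of 9β-CHO | C1=C(O[Si](C(C)C)(C(C)C)C(C)C)[C@H](C)[C@](C)(/C=C/I)[C@H]2CCC=C(C)[C@]12C | intermediate
11 | 6β,7β-epoxide of 10 (7α-triisopropylsilyloxy, 8β-Me) | [C@@H]1(O3)[C@@]3(O[Si](C(C)C)(C(C)C)C(C)C)[C@H](C)[C@](C)(/C=C/I)[C@H]2CCC=C(C)[C@]12C | intermediate (not isolated)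
12 | 6β-(triisopropylsilyloxy) 7-ketone, 8β-Me | CC(C)[Si](C(C)C)(C(C)C)O[C@@H]1C(=O)[C@H](C)[C@](C)(/C=C/I)[C@H]2CCC=C(C)[C@]12C | intermediate (not isolated)
13 | 6β-hydroxy 7-ketone, 8β-Me (expected isomer; C6 and C8 epimers are carried on) | O[C@@H]1C(=O)[C@H](C)[C@](C)(/C=C/I)[C@H]2CCC=C(C)[C@]12C | intermediate
14 | diosphenol: 6-oxo, C7(OH)=C8(Me) | O=C1C(O)=C(C)[C@](C)(/C=C/I)[C@H]2CCC=C(C)[C@]12C | intermediate
15 | 6-oxo, C7(OSiMe2t-Bu)=C8(Me) | O=C1C(O[Si](C)(C)C(C)(C)C)=C(C)[C@](C)(/C=C/I)[C@H]2CCC=C(C)[C@]12C | intermediate
16 | 6α-hydroxy, C7(OSiMe2t-Bu)=C8(Me) | O[C@H]1C(O[Si](C)(C)C(C)(C)C)=C(C)[C@](C)(/C=C/I)[C@H]2CCC=C(C)[C@]12C | intermediate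
17 | 7β,8β-epoxide of 16 (7α-silyloxy, 8α-Me) | O[C@H]1[C@]2(O[Si](C)(C)C(C)(C)C)O[C@]2(C)[C@](C)(/C=C/I)[C@H]3CCC=C(C)[C@]13C | intermediate (not isolated)
18 | 6α-hydroxy-8β-(tert-butyldimethylsilyloxy)-8α-methyl 7-ketone | O[C@H]1C(=O)[C@](C)(O[Si](C)(C)C(C)(C)C)[C@](C)(/C=C/I)[C@H]2CCC=C(C)[C@]12C | intermediate
19 | 6α,7β-diol, 8β-(tert-butyldimethylsilyloxy), 8α-Me | O[C@H]1[C@H](O)[C@](C)(O[Si](C)(C)C(C)(C)C)[C@](C)(/C=C/I)[C@H]2CCC=C(C)[C@]12C | intermediate
20 | 6α,7β-diacetate, 8β-(tert-butyldimethylsilyloxy), 8α-Me | CC(=O)O[C@H]1[C@H](OC(C)=O)[C@](C)(O[Si](C)(C)C(C)(C)C)[C@](C)(/C=C/I)[C@H]2CCC=C(C)[C@]12C | intermediate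
21 | 6α,7β-diacetoxy-8β-hydroxy-8α-methyl E-iodoalkene | CC(=O)O[C@H]1[C@H](OC(C)=O)[C@](C)(O)[C@](C)(/C=C/I)[C@H]2CCC=C(C)[C@]12C | intermediate
22 | 4-bromofuran-2(5H)-one | O=C1C=C(Br)CO1 | starting material
23 | 4-(tributylstannyl)furan-2(5H)-one | O=C1C=C(CO1)[Sn](CCCC)(CCCC)CCCC | intermediate
24 | CNP0383656.1: 6α,7β-diacetoxy-8β-hydroxy clerodane with Δ3 alkene and 9β-[(E)-2-(5-oxo-2,5-dihydrofuran-3-yl)ethenyl] | CC(=O)O[C@H]1[C@H](OC(C)=O)[C@](C)(O)[C@](C)(/C=C/C2=CC(=O)OC2)[C@H]2CCC=C(C)[C@]12C | target

**Step count**

Total: 17 steps. Longest linear sequence: 15 steps (1, 2, 4 to 15, 17); steps 3 and 16 are side branches.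

**Steps most likely to fail**

Step 6 (key step). The tether forces the electronically mismatched orientation: the enol ether terminus C8 must bond to the enal α-carbon. Stepwise Mukaiyama-type addition, oligomerisation, protodesilylation by the acidic catalyst or poor enantiofacial control may therefore take over. Fallback, setting out from 8 and coming back at 9: the tetraenal is cyclised without any Lewis acid, in toluene at 80–100 °C with 2,6-di-tert-butyl-4-methylphenol and a trace of Et3N, to the racemic adduct F1. The fixed alkene geometries and the exo tether should still give the trans-fused, formyl-endo relative configuration. The enantiomers are then separated by preparative chromatography on a chiral stationary phase (amylose tris(3,5-dimethylphenylcarbamate)), and the enantiomer identical with 9 enters step 7.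

Step 13. The C7 carbonyl is flanked on the α-face by the two syn-axial methyls and on the β-face by the axial 8-silyloxy group, so hydride may be delivered to the wrong face or not at all. Fallback, setting out from 18 and coming back at 19: 18 is equilibrated with an amine base (DBU, toluene, rt to 60 °C) through the C6/C7 enediol to the transposed α-ketol, the 7β-hydroxy 6-ketone F2. There the C7 configuration is set by protonation under thermodynamic control, since a 7α-oxygen would be syn-axial to both C19 and C20, and the crowded C6 is trigonal. Reduction of F2 with NaBH4 (MeOH, −20 °C) should then add hydride to C6 from the β-face, anti to the axial C19 methyl on C5, and give 19.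

Step 5. Silyl triflate and amine may also convert the enal into its 1-silyloxydiene by γ-deprotonation, or give a mixture of enol ether geometries, and either would spoil the key step. Fallback, setting out from 2 and 6 and coming back at 8: the order is changed so that the ketone is enolised before any aldehyde exists. Suzuki coupling of 2 with 6 under the conditions of step 4 gives the trienone F3. Treatment with i-Pr3SiOTf and Et3N gives the silyloxytetraene F4. Cross-metathesis of the terminal alkene of F4 with methacrolein 3 under the conditions of step 2 then gives 8.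

**Further compounds**

F1 | step 6 | racemic adduct (9 and its enantiomer, 1:1) | C1=C(O[Si](C(C)C)(C(C)C)C(C)C)[C@H](C)[C@](C)(C=O)[C@H]2CCC=C(C)[C@]12C.C1=C(O[Si](C(C)C)(C(C)C)C(C)C)[C@@H](C)[C@@](C)(C=O)[C@@H]2CCC=C(C)[C@@]12C
F2 | step 13 | 7β-hydroxy-8β-(tert-butyldimethylsilyloxy)-8α-methyl 6-ketone | O=C1[C@H](O)[C@](C)(O[Si](C)(C)C(C)(C)C)[C@](C)(/C=C/I)[C@H]2CCC=C(C)[C@]12C
F3 | step 5 | (4E,6Z)-5,6-dimethylundeca-4,6,10-trien-3-one | C=CCC/C=C(C)\C(C)=C\C(=O)CC
F4 | step 5 | (2Z,4E,6Z)-5,6-dimethyl-3-(triisopropylsilyloxy)undeca-2,4,6,10-tetraene | C=CCC/C=C(C)\C(C)=C\C(O[Si](C(C)C)(C(C)C)C(C)C)=C\C
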